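**Retrosynthetic overview**
- Glyinflanin C is a dibenzoylmethane. The 1,3-diketone is cut at the C(=O)–CH2 bond next to the chromene ring (Claisen acylation), giving a ring-B methyl ketone enolate and an activated 7-silyloxy-2,2-dimethylchromene-6-carboxylic acid.
- Feature the strategy rests on: in the 4-hydroxy-3-prenylphenyl ring (ring B) the chain C5'–C4'(O)–C3'–CH2CH=CMe2 is the intact skeleton of 6-methylhept-5-en-2-one, and the acyl group at C1' para to O4' marks an oxygenated diene plus alkynone cycloaddition.
- Ring B is therefore built de novo: a 1-amino-3-silyloxydiene from the terpenoid ketone adds to but-3-yn-2-one (bonds C2'–C3' and C6'–C1') and loses dimethylamine. No phenol is ever prenylated.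
- The chromene acid comes from umbelliferone: the pyran ring is already fused linearly, the lactone becomes the gem-dimethyl ether with MeMgBr, and C6 is formylated ortho to the phenol, then silylated and oxidised.
- Ring order: pyran ring present from the start (coumarin), benzene ring B closed in step 3, fragments joined in step 9, both silyl ethers removed last.

Key step: step 3

Remark: the target has no stereocentre and no stereogenic double bond, so it is achiral and no enantiocontrol is needed. The diketone is drawn in the keto form of the given SMILES, although it should exist largely as an enol.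

**Step 1**
Reactants: 1 6-methylhept-5-en-2-one; 2 N,N-dimethylformamide dimethyl acetal
Product: 3 (1E)-1-(dimethylamino)-7-methylocta-1,6-dien-3-one
Conditions: 2 (3 equiv, neat), 110 °C, MeOH distilled off
Reagents that add atoms: none
Why: Enaminone formation by condensation of a methyl ketone with a formamide acetal; the unhindered CH3 should react in preference to the α'-CH2, and the trans vinylogous amide is the stable isomer.

**Step 2**
Reactants: 3 (1E)-1-(dimethylamino)-7-methylocta-1,6-dien-3-one
Product: 5 (1E,3Z)-3-(tert-butyldimethylsilyloxy)-N,N,7-trimethylocta-1,3,6-trien-1-amine, via potassium (1E,3Z)-1-(dimethylamino)-7-methylocta-1,3,6-trien-3-olate 4 (not isolated)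
Conditions: KHMDS (1.05 equiv), THF, −78 °C; TBSCl, −78 °C → rt; pentane, filtration, used crude
Reagents that add atoms: tert-butyldimethylsilyl chloride, CC(C)(C)[Si](C)(C)Cl
Why: α'-Deprotonation of the vinylogous amide and O-silylation of the cross-conjugated dienolate is the standard preparation of 1-amino-3-silyloxybutadienes; the amide-like enolate should form with the chain away from the vinyl arm (allylic strain), which gives the 3Z diene.

**Step 3**
Reactants: 5 (1E,3Z)-3-(tert-butyldimethylsilyloxy)-N,N,7-trimethylocta-1,3,6-trien-1-amine; 6 but-3-yn-2-one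
Product: 8 1-[4-(tert-butyldimethylsilyloxy)-3-(3-methylbut-2-enyl)phenyl]ethanone, via 1-[cis-4-(tert-butyldimethylsilyloxy)-6-(dimethylamino)-3-(3-methylbut-2-enyl)cyclohexa-1,4-dien-1-yl]ethanone 7 (not isolated)
Conditions: 6 (1.5 equiv), PhMe, 0 °C → rt; then 60 °C (loss of Me2NH)
Reagents that add atoms: none
Why: The electron-rich diene 5 and the ynone 6 should combine in a normal-demand, probably asynchronous [4+2] cycloaddition in which the diene terminus C4 (future C3', carrying the prenyl CH2) bonds to the alkyne CH (C2') and the aminated terminus C1 (C6') bonds to the acyl-bearing alkyne carbon (C1'), giving cyclohexa-1,4-diene 7; its C3'–H is doubly allylic and vinylogously α to the ketone while NMe2 sits β to the same carbonyl, so 1,4-elimination of dimethylamine (vinylogous E1cB, driven by aromatisation) should follow on warming. The closest known reaction type is the Diels–Alder benzannulation of 1-amino-3-silyloxybutadienes and related 1,3-dioxygenated dienes with acetylenic ketones and esters, followed by loss of the amine or alcohol. Ring B is closed by intermolecular [4+2] cycloaddition (two C–C bonds, six-membered carbocycle). No stereocentre survives: the two sp3 carbons of 7 (cis by suprafacial addition to the 1E,3Z diene) are both flattened on aromatisation. The step needs regioselectivity (acetyl para to OTBS and meta to prenyl), secured because the amino and silyloxy donors both raise the HOMO coefficient at C4, which pairs with the β-carbon of the ynone, and it needs an accessible s-cis diene, secured by the 3Z geometry that keeps the chain outside. The isolated trisubstituted olefin is no diene partner, and acid-free conditions keep silicon on oxygen, so the phenol should emerge as its TBS ether.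

**Step 4**
Reactants: 9 umbelliferone (7-hydroxy-2H-chromen-2-one)
Product: 11 2,2-dimethyl-2H-chromen-7-ol, via 4-[(1Z)-3-hydroxy-3-methylbut-1-enyl]benzene-1,3-diol 10 (not isolated)
Conditions: MeMgBr (5 equiv), THF, 0 °C → 65 °C; then 1 M HCl, 0 °C → rt
Reagents that add atoms: methylmagnesium bromide, C[Mg]Br
Why: Double Grignard addition to the coumarin lactone gives the Z-configured tertiary allylic alcohol, which on acidification should ionise and be trapped by the ortho phenol (6-membered cyclodehydration), the classical coumarin to 2,2-dimethylchromene conversion; the excess reagent compensates for the deactivating magnesium phenoxide.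

**Step 5**
Reactants: 11 2,2-dimethyl-2H-chromen-7-ol
Product: 13 7-hydroxy-2,2-dimethyl-2H-chromene-6-carbaldehyde, via 6-(hydroxymethyl)-2,2-dimethyl-2H-chromen-7-ol 12 (not isolated)
Conditions: MgCl2 (2 equiv), Et3N (4 equiv), (CH2O)n (6 equiv), MeCN, 80 °C; cold dilute HCl work-up
Reagents that add atoms: paraformaldehyde (as formaldehyde), C=O
Why: Magnesium-phenoxide-directed ortho-formylation delivers formaldehyde within the chelate to an ortho carbon, and a second formaldehyde oxidises the salicyl alcohol 12 by hydride transfer; C6 should be preferred over C8, which is flanked by both oxygens.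

**Step 6**
Reactants: 13 7-hydroxy-2,2-dimethyl-2H-chromene-6-carbaldehyde
Product: 14 7-(tert-butyldimethylsilyloxy)-2,2-dimethyl-2H-chromene-6-carbaldehyde
Conditions: TBSCl (1.3 equiv), imidazole (2.5 equiv), DMAP (cat.), DMF, rt
Reagents that add atoms: tert-butyldimethylsilyl chloride, CC(C)(C)[Si](C)(C)Cl
Why: Imidazole-mediated silylation of a phenol; masking the chelated OH allows activation of the acid and keeps an acidic phenol away from the enolate in step 9.

**Step 7**
Reactants: 14 7-(tert-butyldimethylsilyloxy)-2,2-dimethyl-2H-chromene-6-carbaldehyde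
Product: 15 7-(tert-butyldimethylsilyloxy)-2,2-dimethyl-2H-chromene-6-carboxylic acid
Conditions: NaClO2, NaH2PO4, 2-methylbut-2-ene (20 equiv), t-BuOH/H2O, 0 °C → rt
Reagents that add atoms: sodium chlorite, [Na+].[O-]Cl=O
Why: Pinnick oxidation is chemoselective for the aldehyde; the large excess of 2-methylbut-2-ene scavenges HOCl, so the chromene olefin should be spared, and the aryl silyl ether is stable at the buffered pH.

**Step 8**
Reactants: 15 7-(tert-butyldimethylsilyloxy)-2,2-dimethyl-2H-chromene-6-carboxylic acid
Product: 16 [7-(tert-butyldimethylsilyloxy)-2,2-dimethyl-2H-chromen-6-yl](1H-imidazol-1-yl)methanone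
Conditions: CDI (1.1 equiv), THF, rt → 40 °C; concentrated, used crude
Reagents that add atoms: 1,1'-carbonyldiimidazole, O=C(n1ccnc1)n1ccnc1
Why: Acid activation with CDI gives the N-acylimidazole under neutral conditions, avoiding the HCl of acid chloride formation that would endanger the chromene and the silyl ether.

**Step 9**
Reactants: 8 1-[4-(tert-butyldimethylsilyloxy)-3-(3-methylbut-2-enyl)phenyl]ethanone; 16 [7-(tert-butyldimethylsilyloxy)-2,2-dimethyl-2H-chromen-6-yl](1H-imidazol-1-yl)methanone
Product: 18 1-[7-(tert-butyldimethylsilyloxy)-2,2-dimethyl-2H-chromen-6-yl]-3-[4-(tert-butyldimethylsilyloxy)-3-(3-methylbut-2-enyl)phenyl]propane-1,3-dione, via lithium 1-[4-(tert-butyldimethylsilyloxy)-3-(3-methylbut-2-enyl)phenyl]ethen-1-olate 17 (not isolated)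
Conditions: LiHMDS (2.2 equiv), THF, −78 °C; then 16, −78 → 0 °C; AcOH quench
Reagents that add atoms: none
Why: Crossed Claisen C-acylation of a ketone lithium enolate with an N-acylimidazole; the second equivalent of base deprotonates the 1,3-diketone as it forms and drives the acylation, and 16 has no α-hydrogen, so only one enolate is present.

**Step 10**
Reactants: 18 the bis-silyl diketone
Product: 19 Glyinflanin C, 1-(7-hydroxy-2,2-dimethyl-2H-chromen-6-yl)-3-[4-hydroxy-3-(3-methylbut-2-enyl)phenyl]propane-1,3-dione
Conditions: TBAF (2.5 equiv), AcOH (2.5 equiv), THF, 0 °C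
Reagents that add atoms: none
Why: Fluoride cleavage of both aryl silyl ethers under acetic acid buffering should free the phenols without the strong acid that would cyclise the ortho-prenylphenol to a chroman or the ortho-hydroxy diketone to a flavone.

**Compound list**
1 | 6-methylhept-5-en-2-one | CC(=O)CCC=C(C)C | starting material
2 | N,N-dimethylformamide dimethyl acetal | COC(OC)N(C)C | starting material
3 | (1E)-1-(dimethylamino)-7-methylocta-1,6-dien-3-one | CN(C)/C=C/C(=O)CCC=C(C)C | intermediate
4 | potassium (1E,3Z)-1-(dimethylamino)-7-methylocta-1,3,6-trien-3-olate | CN(C)/C=C/C([O-])=C/CC=C(C)C.[K+] | intermediate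
5 | (1E,3Z)-3-(tert-butyldimethylsilyloxy)-N,N,7-trimethylocta-1,3,6-trien-1-amine | CN(C)/C=C/C(O[Si](C)(C)C(C)(C)C)=C/CC=C(C)C | intermediate
6 | but-3-yn-2-one | CC(=O)C#C | starting material
7 | 1-[cis-4-(tert-butyldimethylsilyloxy)-6-(dimethylamino)-3-(3-methylbut-2-enyl)cyclohexa-1,4-dien-1-yl]ethanone (racemic, one enantiomer drawn) | CC(=O)C1=C[C@H](CC=C(C)C)C(O[Si](C)(C)C(C)(C)C)=C[C@@H]1N(C)C | intermediate
8 | 1-[4-(tert-butyldimethylsilyloxy)-3-(3-methylbut-2-enyl)phenyl]ethanone | CC(=O)c1ccc(O[Si](C)(C)C(C)(C)C)c(CC=C(C)C)c1 | intermediate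
9 | umbelliferone | O=c1ccc2ccc(O)cc2o1 | starting material
10 | 4-[(1Z)-3-hydroxy-3-methylbut-1-enyl]benzene-1,3-diol | CC(C)(O)/C=C\c1ccc(O)cc1O | intermediate
11 | 2,2-dimethyl-2H-chromen-7-ol | CC1(C)C=Cc2ccc(O)cc2O1 | intermediate
12 | 6-(hydroxymethyl)-2,2-dimethyl-2H-chromen-7-ol (present as its magnesium salt) | CC1(C)C=Cc2cc(CO)c(O)cc2O1 | intermediate
13 | 7-hydroxy-2,2-dimethyl-2H-chromene-6-carbaldehyde | CC1(C)C=Cc2cc(C=O)c(O)cc2O1 | intermediate
14 | 7-(tert-butyldimethylsilyloxy)-2,2-dimethyl-2H-chromene-6-carbaldehyde | CC1(C)C=Cc2cc(C=O)c(O[Si](C)(C)C(C)(C)C)cc2O1 | intermediate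
15 | 7-(tert-butyldimethylsilyloxy)-2,2-dimethyl-2H-chromene-6-carboxylic acid | CC1(C)C=Cc2cc(C(=O)O)c(O[Si](C)(C)C(C)(C)C)cc2O1 | intermediate
16 | [7-(tert-butyldimethylsilyloxy)-2,2-dimethyl-2H-chromen-6-yl](1H-imidazol-1-yl)methanone | CC1(C)C=Cc2cc(C(=O)n3ccnc3)c(O[Si](C)(C)C(C)(C)C)cc2O1 | intermediate
17 | lithium 1-[4-(tert-butyldimethylsilyloxy)-3-(3-methylbut-2-enyl)phenyl]ethen-1-olate | [Li+].[O-]C(=C)c1ccc(O[Si](C)(C)C(C)(C)C)c(CC=C(C)C)c1 | intermediate
18 | 1-[7-(tert-butyldimethylsilyloxy)-2,2-dimethyl-2H-chromen-6-yl]-3-[4-(tert-butyldimethylsilyloxy)-3-(3-methylbut-2-enyl)phenyl]propane-1,3-dione | CC(C)=CCc1cc(C(=O)CC(=O)c2cc3c(cc2O[Si](C)(C)C(C)(C)C)OC(C)(C)C=C3)ccc1O[Si](C)(C)C(C)(C)C | intermediate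
19 | Glyinflanin C | CC(C)=CCc1cc(C(=O)CC(=O)c2cc3c(cc2O)OC(C)(C)C=C3)ccc1O | target

**Step count**
Total: 10 steps. Longest linear sequence: 7 steps (steps 4–10, from umbelliferone); the ring-B branch is 5 steps (1–3, 9, 10).

**Steps most likely to fail**

1. Step 3. The ynone may be consumed by conjugate addition of the liberated dimethylamine or by oligomerisation. The diene may add in a stepwise Michael fashion without ring closure. The 4-substituted diene may react slowly, and the enol ether may hydrolyse before aromatisation. Fallback, setting out from 5 and returning at 8: the cycloaddition is run with but-3-en-2-one (PhMe, rt), the best-established dienophile class for these dienes, to give 1-[4-(tert-butyldimethylsilyloxy)-2-(dimethylamino)-5-(3-methylbut-2-enyl)cyclohex-3-en-1-yl]ethanone F1. Dilute HCl in THF then hydrolyses the enol ether and eliminates the amine to 4-acetyl-6-(3-methylbut-2-enyl)cyclohex-2-en-1-one F2. One equivalent of DDQ in dioxane at rt dehydrogenates this readily enolised 4-acylcyclohexenone to 1-[4-hydroxy-3-(3-methylbut-2-enyl)phenyl]ethanone F3, the limited oxidant and low temperature guarding against oxidative cyclisation of the ortho-prenylphenol. TBSCl/imidazole in DMF then gives 8.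

2. Step 5. Formylation may occur at the wrong ortho position (C8), or formaldehyde and the magnesium Lewis acid may attack the electron-rich chromene double bond. Fallback, setting out from 11 and returning at 13: the olefin is saturated (H2, Pd/C, EtOAc) to 2,2-dimethyl-3,4-dihydro-2H-chromen-7-ol F4. Vilsmeier–Haack formylation (POCl3, DMF, MeCN, 0 °C → rt, aqueous NaOAc) should then attack para to the ring oxygen, as in resorcinol, to give 7-hydroxy-2,2-dimethyl-3,4-dihydro-2H-chromene-6-carbaldehyde F5. DDQ in dioxane at reflux dehydrogenates the chroman through the para-quinone methide to give 13.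

3. Step 9. C-acylation by the hindered, electron-rich ortho-silyloxy aroyl donor may be slow, and O-acylation, silyl transfer or proton exchange with the product may stop the reaction early. Fallback, setting out from 8 and 14 and returning at 18: the lithium enolate of 8 (LDA, THF, −78 °C) is added to aldehyde 14 in an aldol reaction, quenched cold, to give racemic 1-[4-(tert-butyldimethylsilyloxy)-3-(3-methylbut-2-enyl)phenyl]-3-[7-(tert-butyldimethylsilyloxy)-2,2-dimethyl-2H-chromen-6-yl]-3-hydroxypropan-1-one F6. Dess–Martin periodinane (NaHCO3, CH2Cl2, 0 °C → rt) oxidises it to 18, which removes the new carbinol centre.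

**Further compounds**
F1 | step 3 | 1-[4-(tert-butyldimethylsilyloxy)-2-(dimethylamino)-5-(3-methylbut-2-enyl)cyclohex-3-en-1-yl]ethanone (racemic diastereomer mixture) | CC(=O)C1CC(CC=C(C)C)C(O[Si](C)(C)C(C)(C)C)=CC1N(C)C
F2 | step 3 | 4-acetyl-6-(3-methylbut-2-enyl)cyclohex-2-en-1-one (racemic diastereomer mixture) | CC(=O)C1CC(CC=C(C)C)C(=O)C=C1
F3 | step 3 | 1-[4-hydroxy-3-(3-methylbut-2-enyl)phenyl]ethanone | CC(=O)c1ccc(O)c(CC=C(C)C)c1
F4 | step 5 | 2,2-dimethyl-3,4-dihydro-2H-chromen-7-ol | CC1(C)CCc2ccc(O)cc2O1
F5 | step 5 | 7-hydroxy-2,2-dimethyl-3,4-dihydro-2H-chromene-6-carbaldehyde | CC1(C)CCc2cc(C=O)c(O)cc2O1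
F6 | step 9 | 1-[4-(tert-butyldimethylsilyloxy)-3-(3-methylbut-2-enyl)phenyl]-3-[7-(tert-butyldimethylsilyloxy)-2,2-dimethyl-2H-chromen-6-yl]-3-hydroxypropan-1-one (racemic) | CC(C)=CCc1cc(C(=O)CC(O)c2cc3c(cc2O[Si](C)(C)C(C)(C)C)OC(C)(C)C=C3)ccc1O[Si](C)(C)C(C)(C)C
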